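**Retrosynthetic overview**

- Rhopaloic acid B (20) is the cis-(2R,5R) oxane. The acrylic acid comes from terminal alkyne 18 by branched methoxycarbonylation, and 18 from aldehyde 17. The side chain comes from iodide 10 and farnesyl phenyl sulfone 13 by alkylation and desulfonylation.
- The two arms (acetal carbon on C2, ester carbon on C5, as in 8) are the two carbons of the etheno bridge of (1R,4S)-2-oxabicyclo[2.2.2]oct-5-ene 6, cleaved by unsymmetrical ozonolysis after the surplus carboxyl on C6 has been removed by radical decarboxylation.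
- Feature on which the plan rests: the oxane ring O1–C2–C3–C4–C5–C6 with cis substituents on C2 and C5 is the oxygen-containing six-membered ring of a 2-oxabicyclo[2.2.2]oct-5-ene whose bridgeheads are C2 and C5, so cis is fixed by the bicycle.
- Only one ring is formed: the oxane, in step 1, by a copper–bis(oxazoline)-catalysed hetero-Diels–Alder reaction of cyclohexa-1,3-diene with ethyl glyoxylate (bonds O1–C2 and C5–C6).

Key step: step 1

Assumption: (S,S)-t-Bu-box, 2,2'-(propane-2,2-diyl)bis[(4S)-4-tert-butyl-4,5-dihydro-1,3-oxazole], is taken as the ligand enantiomer that leads to the (1R,3S,4S) adduct; if the sense of induction is the opposite, the (R,R) ligand is used and nothing else changes.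
Remark: compound 6 is a volatile ether and is meant to be isolated by careful distillation and carried on as a solution.

**Route**

Step 1
Reactants: 1 cyclohexa-1,3-diene; 2 ethyl glyoxylate
Product: 3 ethyl (1R,3S,4S)-2-oxabicyclo[2.2.2]oct-5-ene-3-carboxylate (endo adduct)
Conditions: Cu(OTf)2 (10 mol%), (S,S)-t-Bu-box (11 mol%), CH2Cl2, 0 °C → rt; glyoxylate freshly distilled
Reagents that add atoms: none
Why: The glyoxylate chelates the divalent copper centre of the Cu(OTf)2–bis(oxazoline) complex through its aldehyde and ester oxygens, and the activated C=O adds across the termini of the s-cis diene in a concerted, asynchronous hetero-Diels–Alder reaction, the closest known type being bis(oxazoline)–copper-catalysed glyoxylate cycloadditions to cyclic dienes. The oxane ring O2–C1–C7–C8–C4–C3 is closed by the [4+2] cycloaddition itself, both ring bonds (O2–C1 and C3–C4) forming in the same step as part of the bicycle. C1 and C4 are bridgeheads, so their cis relationship follows from suprafacial addition to the ring diene, and their absolute configuration follows from the aldehyde face left open by the tert-butyl groups of the ligand. C3 is set by the endo approach of the chelated ester (ester syn to the new C5=C6 bridge) and is erased in step 3. The step needs enantioface selection and cycloaddition in preference to the glyoxylate-ene reaction; the rigid chelate should secure the first and the locked s-cis geometry of the diene the second, while regiochemistry is no issue because the diene is symmetric.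

Step 2
Reactants: 3 ethyl (1R,3S,4S)-2-oxabicyclo[2.2.2]oct-5-ene-3-carboxylate
Product: 4 (1R,3S,4S)-2-oxabicyclo[2.2.2]oct-5-ene-3-carboxylic acid
Conditions: LiOH·H2O, THF/H2O, 0 °C → rt; then 1 M HCl
Reagents that add atoms: lithium hydroxide, [Li+].[OH-]
Why: Saponification of the unhindered α-alkoxy ester frees the acid needed for decarboxylation, and the base-sensitive centre C3 is of no consequence because it is erased in step 3.

Step 3
Reactants: 4 (1R,3S,4S)-2-oxabicyclo[2.2.2]oct-5-ene-3-carboxylic acid
Product: 6 (1R,4S)-2-oxabicyclo[2.2.2]oct-5-ene, via thiohydroxamate ester 5 (not isolated)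
Conditions: N-hydroxypyridine-2-thione, DCC, DMAP (cat.), CH2Cl2, 0 °C, dark; then t-BuSH (excess), hν (tungsten lamp), rt
Reagents that add atoms: none
Why: Barton reductive decarboxylation: photolysis of the thiohydroxamate ester releases CO2 and an α-alkoxy radical at C3 that is stabilised by the ring oxygen and should be reduced by the thiol faster than it can rearrange by 3-exo attack on the C5=C6 bridge (which would lead to a less stabilised secondary alkyl radical), so that C3 becomes the ring CH2 and the bridgeheads C1 and C4 stay untouched.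

Step 4
Reactants: 6 (1R,4S)-2-oxabicyclo[2.2.2]oct-5-ene
Product: 8 methyl (3R,6R)-6-(dimethoxymethyl)oxane-3-carboxylate, via methoxy hydroperoxide 7 (not isolated)
Conditions: O3, CH2Cl2/MeOH, TsOH·H2O (cat.), −78 °C → rt; NaHCO3; then Ac2O, Et3N, CH2Cl2, 0 °C → rt
Reagents that add atoms: ozone, [O-][O+]=O; methanol, CO
Why: Unsymmetrical ozonolysis by the Criegee mechanism: the primary ozonide should fragment so that the carbonyl oxide forms on C5, remote from the electron-withdrawing allylic C1–O bond, and is trapped by methanol as the methoxy hydroperoxide while the aldehyde on C6 is acetalised under TsOH, and Ac2O/Et3N then dehydrates the methoxy hydroperoxide to the methyl ester with the epimerisable α-alkoxy aldehyde already masked.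

Step 5
Reactants: 8 methyl (3R,6R)-6-(dimethoxymethyl)oxane-3-carboxylate
Product: 9 [(3S,6R)-6-(dimethoxymethyl)oxan-3-yl]methanol
Conditions: LiAlH4, THF, 0 °C
Reagents that add atoms: none
Why: Hydride reduction of the methyl ester gives the primary alcohol, the dimethyl acetal being inert to LiAlH4 and the ring centres not being deprotonated (the descriptor at C3 changes only because the substituent priorities change).

Step 6
Reactants: 9 [(3S,6R)-6-(dimethoxymethyl)oxan-3-yl]methanol
Product: 10 (2R,5R)-2-(dimethoxymethyl)-5-(iodomethyl)oxane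
Conditions: I2, PPh3, imidazole, CH2Cl2, 0 °C → rt
Reagents that add atoms: iodine, II
Why: Appel-type iodination replaces the primary hydroxyl by SN2 displacement at the exocyclic CH2, so no ring stereocentre is involved and imidazole keeps the acetal from acid.

Step 7
Reactants: 11 (2E,6E)-farnesol
Product: 12 (2E,6E)-farnesyl bromide
Conditions: PBr3, Et2O, −10 °C
Reagents that add atoms: phosphorus tribromide, BrP(Br)Br
Why: Bromination of the primary allylic alcohol through its phosphite ester at low temperature should proceed by SN2 displacement without allylic transposition or E/Z isomerisation.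

Step 8
Reactants: 12 (2E,6E)-farnesyl bromide
Product: 13 [(2E,6E)-3,7,11-trimethyldodeca-2,6,10-trien-1-yl]sulfonylbenzene (farnesyl phenyl sulfone)
Conditions: PhSO2Na, DMF, rt
Reagents that add atoms: sodium benzenesulfinate, [Na+].[O-]S(=O)c1ccccc1
Why: S-Alkylation of the soft sulfinate anion by the primary allylic bromide (SN2) gives the allylic sulfone with the 2E geometry intact.

Step 9
Reactants: 13 farnesyl phenyl sulfone; 10 (2R,5R)-2-(dimethoxymethyl)-5-(iodomethyl)oxane
Product: 15 (2R,5S)-5-[(3E,7E)-2-(benzenesulfonyl)-4,8,12-trimethyltrideca-3,7,11-trien-1-yl]-2-(dimethoxymethyl)oxane (cis ring; both epimers at the sulfone carbon), via lithiated sulfone 14 (not isolated)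
Conditions: 13 (1.2 equiv), n-BuLi, THF/HMPA, −78 °C; then 10, −78 → −20 °C
Reagents that add atoms: none
Why: Alkylation of an α-sulfonyl carbanion: the lithiated allylic sulfone reacts at its α-carbon with the primary iodide (SN2), the alkenes keep their E geometry because the charge is localised next to sulfur, and the new sulfone-bearing centre is of no consequence because it is removed in step 10.

Step 10
Reactants: 15 (2R,5S)-5-[(3E,7E)-2-(benzenesulfonyl)-4,8,12-trimethyltrideca-3,7,11-trien-1-yl]-2-(dimethoxymethyl)oxane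
Product: 16 (2R,5R)-2-(dimethoxymethyl)-5-[(3E,7E)-4,8,12-trimethyltrideca-3,7,11-trien-1-yl]oxane
Conditions: PdCl2(dppp) (5 mol%), LiBHEt3, THF, 0 °C
Reagents that add atoms: none
Why: Palladium-catalysed hydride desulfonylation of an allylic sulfone: zerovalent palladium formed from PdCl2(dppp) and LiBHEt3 ionises the C–S bond to a π-allyl complex and hydride is delivered to the less substituted terminus, which should leave the trisubstituted 3E alkene in place where dissolving-metal reduction would scramble it.

Step 11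
Reactants: 16 (2R,5R)-2-(dimethoxymethyl)-5-[(3E,7E)-4,8,12-trimethyltrideca-3,7,11-trien-1-yl]oxane
Product: 17 (2R,5R)-5-[(3E,7E)-4,8,12-trimethyltrideca-3,7,11-trien-1-yl]oxane-2-carbaldehyde
Conditions: 1 M aq. HCl/THF (1:4), rt; used at once
Reagents that add atoms: water, O
Why: Acid-catalysed acetal hydrolysis in dilute aqueous acid at room temperature frees the aldehyde under conditions that isolated trisubstituted alkenes tolerate, and immediate use gives the less stable cis centre C2 little time to epimerise.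

Step 12
Reactants: 17 (2R,5R)-5-[(3E,7E)-4,8,12-trimethyltrideca-3,7,11-trien-1-yl]oxane-2-carbaldehyde
Product: 18 (2R,5R)-2-ethynyl-5-[(3E,7E)-4,8,12-trimethyltrideca-3,7,11-trien-1-yl]oxane
Conditions: dimethyl (1-diazo-2-oxopropyl)phosphonate, K2CO3, MeOH, 0 °C → rt
Reagents that add atoms: dimethyl (1-diazo-2-oxopropyl)phosphonate, COP(=O)(OC)C(=[N+]=[N-])C(C)=O
Why: Seyferth–Gilbert homologation in the Ohira–Bestmann modification: the diazomethylphosphonate anion formed by methanolysis adds to the aldehyde, and loss of phosphate and N2 followed by 1,2-hydride shift of the alkylidene carbene gives the terminal alkyne under conditions mild enough to keep the α-alkoxy centre C2.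

Step 13
Reactants: 18 (2R,5R)-2-ethynyl-5-[(3E,7E)-4,8,12-trimethyltrideca-3,7,11-trien-1-yl]oxane
Product: 19 methyl 2-[(2R,5R)-5-[(3E,7E)-4,8,12-trimethyltrideca-3,7,11-trien-1-yl]oxan-2-yl]prop-2-enoate
Conditions: Pd(OAc)2 (2 mol%), 2-(diphenylphosphino)pyridine (40 mol%), MsOH (20 mol%), CO (20 bar), MeOH/CH2Cl2, 50 °C
Reagents that add atoms: carbon monoxide, [C-]#[O+]; methanol, CO
Why: Palladium-catalysed Markovnikov methoxycarbonylation of a terminal alkyne: with the P,N ligand the palladium hydride adds so that palladium sits on the internal carbon, and CO insertion with methanolysis should give the 2-substituted acrylate, the acid being held as the pyridinium salt of the excess ligand so that the trisubstituted alkenes are spared.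

Step 14
Reactants: 19 methyl 2-[(2R,5R)-5-[(3E,7E)-4,8,12-trimethyltrideca-3,7,11-trien-1-yl]oxan-2-yl]prop-2-enoate
Product: 20 rhopaloic acid B, 2-[(2R,5R)-5-[(3E,7E)-4,8,12-trimethyltrideca-3,7,11-trien-1-yl]oxan-2-yl]prop-2-enoic acid
Conditions: LiOH·H2O, THF/MeOH/H2O, rt; then 1 M HCl, 0 °C, to pH 3
Reagents that add atoms: lithium hydroxide, [Li+].[OH-]
Why: Saponification of the methyl ester at room temperature frees the acrylic acid, and mild cold acidification avoids conjugate addition and isomerisation of the exocyclic alkene.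

**Compound list**

1 | cyclohexa-1,3-diene | C1=CC=CCC1 | starting material
2 | ethyl glyoxylate | CCOC(=O)C=O | starting material
3 | ethyl (1R,3S,4S)-2-oxabicyclo[2.2.2]oct-5-ene-3-carboxylate | [C@H]1(C=C2)CC[C@@H]2[C@@H](C(=O)OCC)O1 | intermediate
4 | (1R,3S,4S)-2-oxabicyclo[2.2.2]oct-5-ene-3-carboxylic acid | [C@H]1(C=C2)CC[C@@H]2[C@@H](C(=O)O)O1 | intermediate
5 | 2-thioxopyridin-1(2H)-yl (1R,3S,4S)-2-oxabicyclo[2.2.2]oct-5-ene-3-carboxylate | [C@H]1(C=C2)CC[C@@H]2[C@@H](C(=O)ON3C=CC=CC3=S)O1 | intermediate
6 | (1R,4S)-2-oxabicyclo[2.2.2]oct-5-ene | [C@H]1(C=C2)CC[C@@H]2CO1 | intermediate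
7 | (2R,5R)-2-(dimethoxymethyl)-5-[hydroperoxy(methoxy)methyl]oxane (either configuration at the hydroperoxy carbon) | [C@H]1(C(OC)OC)CC[C@@H](C(OC)OO)CO1 | intermediate
8 | methyl (3R,6R)-6-(dimethoxymethyl)oxane-3-carboxylate | [C@H]1(C(OC)OC)CC[C@@H](C(=O)OC)CO1 | intermediate
9 | [(3S,6R)-6-(dimethoxymethyl)oxan-3-yl]methanol | [C@H]1(C(OC)OC)CC[C@@H](CO)CO1 | intermediate
10 | (2R,5R)-2-(dimethoxymethyl)-5-(iodomethyl)oxane | [C@H]1(C(OC)OC)CC[C@@H](CI)CO1 | intermediate
11 | (2E,6E)-farnesol | OC/C=C(\C)CC/C=C(\C)CCC=C(C)C | starting material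
12 | (2E,6E)-farnesyl bromide | BrC/C=C(\C)CC/C=C(\C)CCC=C(C)C | intermediate
13 | [(2E,6E)-3,7,11-trimethyldodeca-2,6,10-trien-1-yl]sulfonylbenzene | O=S(=O)(C/C=C(\C)CC/C=C(\C)CCC=C(C)C)c1ccccc1 | intermediate
14 | [(2E,6E)-1-(benzenesulfonyl)-3,7,11-trimethyldodeca-2,6,10-trien-1-yl]lithium | [Li]C(/C=C(\C)CC/C=C(\C)CCC=C(C)C)S(=O)(=O)c1ccccc1 | intermediate
15 | (2R,5S)-5-[(3E,7E)-2-(benzenesulfonyl)-4,8,12-trimethyltrideca-3,7,11-trien-1-yl]-2-(dimethoxymethyl)oxane | [C@H]1(C(OC)OC)CC[C@@H](CC(/C=C(\C)CC/C=C(\C)CCC=C(C)C)S(=O)(=O)c2ccccc2)CO1 | intermediate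
16 | (2R,5R)-2-(dimethoxymethyl)-5-[(3E,7E)-4,8,12-trimethyltrideca-3,7,11-trien-1-yl]oxane | [C@H]1(C(OC)OC)CC[C@@H](CC/C=C(\C)CC/C=C(\C)CCC=C(C)C)CO1 | intermediate
17 | (2R,5R)-5-[(3E,7E)-4,8,12-trimethyltrideca-3,7,11-trien-1-yl]oxane-2-carbaldehyde | [C@H]1(C=O)CC[C@@H](CC/C=C(\C)CC/C=C(\C)CCC=C(C)C)CO1 | intermediate
18 | (2R,5R)-2-ethynyl-5-[(3E,7E)-4,8,12-trimethyltrideca-3,7,11-trien-1-yl]oxane | [C@H]1(C#C)CC[C@@H](CC/C=C(\C)CC/C=C(\C)CCC=C(C)C)CO1 | intermediate
19 | methyl 2-[(2R,5R)-5-[(3E,7E)-4,8,12-trimethyltrideca-3,7,11-trien-1-yl]oxan-2-yl]prop-2-enoate | C=C(C(=O)OC)[C@H]1CC[C@@H](CC/C=C(\C)CC/C=C(\C)CCC=C(C)C)CO1 | intermediate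
20 | rhopaloic acid B | C=C(C(=O)O)[C@H]1CC[C@@H](CC/C=C(\C)CC/C=C(\C)CCC=C(C)C)CO1 | target

**Step count and risks**

Total step count: 14. Longest linear sequence: 12 (steps 1–6 and 9–14); steps 7 and 8 form the side branch.

Steps most likely to fail:

Step 4. The primary ozonide may fragment with poor regiocontrol, placing the carbonyl oxide on the bridge carbon next to the ring oxygen, which would give the regioisomeric acetal ester. The fallback tells the two arms apart by the different electrophilicity of two esters instead of by the ozonide. It sets out from 6: ozonolysis in methanolic NaOH (CH2Cl2, −78 °C) should cleave the bridge symmetrically to dimethyl (2R,5R)-oxane-2,5-dicarboxylate F1. NaBH4 in MeOH at 0 °C should reduce only the ester activated by the α-ring oxygen, giving methyl (3R,6R)-6-(hydroxymethyl)oxane-3-carboxylate F2. Dess–Martin oxidation (NaHCO3, CH2Cl2) gives methyl (3R,6R)-6-formyloxane-3-carboxylate F3, which HC(OMe)3 and TsOH (cat.) in MeOH acetalise; the fallback comes back to the route at 8.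

Step 13. Branched selectivity may erode at the hindered propargylic position, the ring may open by β-alkoxide elimination from the vinylpalladium intermediate, or the acid may attack the triene. The fallback builds the acrylate by carbonylation of an enol triflate and sets out from 17. MeMgBr (THF, −78 °C) gives 1-[(2R,5R)-5-[(3E,7E)-4,8,12-trimethyltrideca-3,7,11-trien-1-yl]oxan-2-yl]ethan-1-ol F4 (both carbinol epimers). Dess–Martin oxidation gives 1-[(2R,5R)-5-[(3E,7E)-4,8,12-trimethyltrideca-3,7,11-trien-1-yl]oxan-2-yl]ethan-1-one F5. Kinetic deprotonation at the methyl group with KN(SiMe3)2 (THF, −78 °C) and trapping with PhNTf2 gives 1-[(2R,5R)-5-[(3E,7E)-4,8,12-trimethyltrideca-3,7,11-trien-1-yl]oxan-2-yl]ethenyl trifluoromethanesulfonate F6. Pd(OAc)2/PPh3, CO (1 atm), Et3N, MeOH/DMF then gives the methyl acrylate; the fallback comes back to the route at 19.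

Step 3. The homoallylic α-alkoxy radical may rearrange through closure onto the bridge alkene, thiyl radicals may add to the alkene, or the volatile product may be lost on isolation. The fallback postpones decarboxylation until the alkene is gone and the compound is no longer volatile; it sets out from 4. BnBr and K2CO3 in DMF give benzyl (1R,3S,4S)-2-oxabicyclo[2.2.2]oct-5-ene-3-carboxylate F7. Ozonolysis under the conditions of step 4 should give 2-benzyl 3-methyl (2S,3R,6R)-6-(dimethoxymethyl)oxane-2,3-dicarboxylate F8. Hydrogenolysis (H2, Pd/C, EtOAc) frees (2S,3R,6R)-6-(dimethoxymethyl)-3-(methoxycarbonyl)oxane-2-carboxylic acid F9. Barton decarboxylation through 2-thioxopyridin-1(2H)-yl 3-methyl (2S,3R,6R)-6-(dimethoxymethyl)oxane-2,3-dicarboxylate F10 (N-hydroxypyridine-2-thione, DCC; t-BuSH, hν) removes the carboxyl; the fallback comes back to the route at 8, bypassing 6.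

**Further compounds**

F1 | step 4 | dimethyl (2R,5R)-oxane-2,5-dicarboxylate | [C@H]1(C(=O)OC)CC[C@@H](C(=O)OC)CO1
F2 | step 4 | methyl (3R,6R)-6-(hydroxymethyl)oxane-3-carboxylate | [C@H]1(CO)CC[C@@H](C(=O)OC)CO1
F3 | step 4 | methyl (3R,6R)-6-formyloxane-3-carboxylate | [C@H]1(C=O)CC[C@@H](C(=O)OC)CO1
F4 | step 13 | 1-[(2R,5R)-5-[(3E,7E)-4,8,12-trimethyltrideca-3,7,11-trien-1-yl]oxan-2-yl]ethan-1-ol | CC(O)[C@H]1CC[C@@H](CC/C=C(\C)CC/C=C(\C)CCC=C(C)C)CO1
F5 | step 13 | 1-[(2R,5R)-5-[(3E,7E)-4,8,12-trimethyltrideca-3,7,11-trien-1-yl]oxan-2-yl]ethan-1-one | CC(=O)[C@H]1CC[C@@H](CC/C=C(\C)CC/C=C(\C)CCC=C(C)C)CO1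
F6 | step 13 | 1-[(2R,5R)-5-[(3E,7E)-4,8,12-trimethyltrideca-3,7,11-trien-1-yl]oxan-2-yl]ethenyl trifluoromethanesulfonate | C=C(OS(=O)(=O)C(F)(F)F)[C@H]1CC[C@@H](CC/C=C(\C)CC/C=C(\C)CCC=C(C)C)CO1
F7 | step 3 | benzyl (1R,3S,4S)-2-oxabicyclo[2.2.2]oct-5-ene-3-carboxylate | [C@H]1(C=C2)CC[C@@H]2[C@@H](C(=O)OCc3ccccc3)O1
F8 | step 3 | 2-benzyl 3-methyl (2S,3R,6R)-6-(dimethoxymethyl)oxane-2,3-dicarboxylate | [C@H]1(C(OC)OC)CC[C@@H](C(=O)OC)[C@@H](C(=O)OCc2ccccc2)O1
F9 | step 3 | (2S,3R,6R)-6-(dimethoxymethyl)-3-(methoxycarbonyl)oxane-2-carboxylic acid | [C@H]1(C(OC)OC)CC[C@@H](C(=O)OC)[C@@H](C(=O)O)O1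
F10 | step 3 | 2-thioxopyridin-1(2H)-yl 3-methyl (2S,3R,6R)-6-(dimethoxymethyl)oxane-2,3-dicarboxylate | [C@H]1(C(OC)OC)CC[C@@H](C(=O)OC)[C@@H](C(=O)ON2C=CC=CC2=S)O1
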